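**Plan**
- Cuts, in retrosynthetic order: cap O6–H as O6–benzyl. Cut the O–CH3 bonds at C3' and C4', so ring B becomes a catechol. Cut C3–C1' together with O1–C2 in one event. Then cut C2–C3 (the amide acetal carbon off the acetyl group), the O6–benzyl bond, and C4–C4a (the acetyl group off ring A).
- Enabling feature: C3 is the α-carbon of the vinylogous ester O1–C2=C3–C4=O and is nucleophilic once C2 carries NMe2. Ring B has vicinal oxygens at C3'/C4', so at the o-quinone level C1' is the β-carbon of the O=C3'–C2'=C1' enone. The C5' methoxy group shuts down the rival carbon C6'.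
- Forward: ring A (methoxyhydroquinone) and ring B (3-methoxycatechol) are bought. Ring A is C-acetylated, O6-benzylated and extended to the enaminone. Anodic oxidation of the catechol then joins ring B to C3 and closes ring C (the 4-pyranone) in the same flask.
- Helpers: NMe2 is the activator and leaves in the key step. The catechol/o-quinone oxidation level of ring B is removed by double O-methylation. Benzyl on O6 keeps ring A out of the redox and methylation chemistry and is removed last.
- Stereochemistry: there is none to set. Two transient sp3 carbons of the key step return to sp2.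

Key step: step 4

Remark: the target has no stereocentre, no stereogenic double bond and no hindered aryl axis. It is achiral, so the request for a single enantiomer needs no stereocontrolling step.

**Step 1**
Reactants: 1 2-methoxybenzene-1,4-diol (methoxyhydroquinone)
Product: 2 1-(2,5-dihydroxy-4-methoxyphenyl)ethan-1-one
Conditions: AcOH, BF3·OEt2, 90 °C, N2; then H2O
Reagents that add atoms: acetic acid, CC(=O)O
Why: Friedel–Crafts (Nencki-type) C-acylation with BF3-activated acetic acid should go to the only ring carbon that is both ortho to a hydroxyl and para to the methoxy group, and the chelated o-hydroxy ketone formed resists a second acylation.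

**Step 2**
Reactants: 2 1-(2,5-dihydroxy-4-methoxyphenyl)ethan-1-one
Product: 3 1-[5-(benzyloxy)-2-hydroxy-4-methoxyphenyl]ethan-1-one
Conditions: BnBr (1.05 equiv), K2CO3, acetone, reflux
Reagents that add atoms: benzyl bromide, BrCc1ccccc1
Why: Williamson etherification should select the free 5-OH, because the 2-OH is locked in a hydrogen bond to the ketone and is far less nucleophilic under weak base with one equivalent of halide.

**Step 3**
Reactants: 3 1-[5-(benzyloxy)-2-hydroxy-4-methoxyphenyl]ethan-1-one
Product: 4 (E)-1-[5-(benzyloxy)-2-hydroxy-4-methoxyphenyl]-3-(dimethylamino)prop-2-en-1-one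
Conditions: DMF-DMA (2 equiv), toluene, 100 °C
Reagents that add atoms: N,N-dimethylformamide dimethyl acetal, COC(OC)N(C)C
Why: Condensation of the methyl ketone with the amide acetal is the standard entry to o-hydroxyaryl enaminones, should give the E alkene for steric reasons, and leaves the chelated phenol and the benzyl ether untouched.

**Step 4**
Reactants: 4 (E)-1-[5-(benzyloxy)-2-hydroxy-4-methoxyphenyl]-3-(dimethylamino)prop-2-en-1-one; 5 3-methoxybenzene-1,2-diol (3-methoxycatechol, 1.2 equiv)
Product: 9 6-(benzyloxy)-3-(3,4-dihydroxy-5-methoxyphenyl)-7-methoxy-4H-chromen-4-one, via o-quinone 6 (not isolated), via aryl enaminone 7 (not isolated), via aminochromanone 8 (not isolated)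
Conditions: graphite(+)/Pt(−), divided cell, about +0.4 V vs Ag/AgCl, 2.1 F/mol of 5, 0.2 M NaOAc–AcOH buffer (pH 5)/MeCN 1:1, rt, Ar; then AcOH, 60 °C
Reagents that add atoms: none
Why: Proposed new method: at about +0.4 V only catechol 5 is oxidised (−2 e−, −2 H+) to o-quinone 6, the nucleophilic α-carbon of the push–pull alkene of 4 adds to C5 of 6 (the β-carbon of the O=C1–C6=C5 enone), and tautomerisation re-aromatises ring B to the C-arylated adduct 7, which is in equilibrium with its α-protonated iminium form. The ring A phenol oxygen then adds to the iminium carbon in a 6-exo-trig closure to give 8, and E1cB loss of dimethylamine from 8 creates the C2=C3 bond of the pyranone ring of 9, with the acid finish driving any remaining 7 and 8 through while protons are reduced to hydrogen at the cathode. The closest known reaction types are the anodic oxidation of catechols followed by Michael addition of carbon nucleophiles (EC mechanism, shown with secondary enaminones), the Nenitzescu-type C-arylation of N,N-dimethyl enaminones by quinones in acetic acid, and the domino α-functionalisation/chromone annulation of o-hydroxyaryl enaminones, and the new element is only their combination. No stereocentre is set, because C2 and C3 of 8 both return to sp2 in 9. The step needs chemoselective oxidation, which the expected potential gap of several hundred millivolts between 5 and both the enaminone and the O-benzylated ring A of 4 secures, and attack at C5 rather than C4 of 6, which the C3 methoxy group secures by making C4 the electron-rich end of a vinylogous ester. It also needs a single closure mode, which is secured because neither carbon next to the new bond on ring B bears a hydroxyl, so the benzofuran closure of the Nenitzescu manifold is impossible, while the slow anodic release of 6 into an excess of 4 at pH 5 (dimethylamine protonated) should hold back self-condensation and amine capture of the quinone.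

**Step 5**
Reactants: 9 6-(benzyloxy)-3-(3,4-dihydroxy-5-methoxyphenyl)-7-methoxy-4H-chromen-4-one
Product: 10 6-(benzyloxy)-7-methoxy-3-(3,4,5-trimethoxyphenyl)-4H-chromen-4-one
Conditions: MeI (3 equiv), K2CO3, acetone, reflux, Ar
Reagents that add atoms: iodomethane, CI
Why: Double Williamson O-methylation of the catechol under weak base and inert gas is routine for polyhydroxyisoflavones, and no other acidic OH competes because O6 is benzylated.

**Step 6**
Reactants: 10 6-(benzyloxy)-7-methoxy-3-(3,4,5-trimethoxyphenyl)-4H-chromen-4-one
Product: 11 6-hydroxy-7-methoxy-3-(3,4,5-trimethoxyphenyl)-4H-chromen-4-one (target)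
Conditions: H2 (1 atm), 10% Pd/C, EtOAc–MeOH, rt
Reagents that add atoms: none
Why: Catalytic hydrogenolysis should cleave the benzylic C–O bond faster than it saturates the aryl-substituted C2=C3 bond of the isoflavone, provided the uptake is stopped at one equivalent, and the four aryl methyl ethers are inert.

**Compound list**
1 | 2-methoxybenzene-1,4-diol (methoxyhydroquinone) | COc1cc(O)ccc1O | starting material
2 | 1-(2,5-dihydroxy-4-methoxyphenyl)ethan-1-one | CC(=O)c1cc(O)c(OC)cc1O | intermediate
3 | 1-[5-(benzyloxy)-2-hydroxy-4-methoxyphenyl]ethan-1-one | CC(=O)c1cc(OCc2ccccc2)c(OC)cc1O | intermediate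
4 | (E)-1-[5-(benzyloxy)-2-hydroxy-4-methoxyphenyl]-3-(dimethylamino)prop-2-en-1-one | CN(C)/C=C/C(=O)c1cc(OCc2ccccc2)c(OC)cc1O | intermediate
5 | 3-methoxybenzene-1,2-diol (3-methoxycatechol) | COc1cccc(O)c1O | starting material
6 | 3-methoxycyclohexa-3,5-diene-1,2-dione (3-methoxy-o-benzoquinone, formed at the anode, not isolated) | COC1=CC=CC(=O)C1=O | intermediate
7 | 1-[5-(benzyloxy)-2-hydroxy-4-methoxyphenyl]-2-(3,4-dihydroxy-5-methoxyphenyl)-3-(dimethylamino)prop-2-en-1-one (alkene geometry undefined, not isolated) | CN(C)C=C(c1cc(O)c(O)c(OC)c1)C(=O)c1cc(OCc2ccccc2)c(OC)cc1O | intermediate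
8 | 6-(benzyloxy)-3-(3,4-dihydroxy-5-methoxyphenyl)-2-(dimethylamino)-7-methoxychroman-4-one (racemic mixture of diastereomers, not isolated) | CN(C)C1Oc2cc(OC)c(OCc3ccccc3)cc2C(=O)C1c1cc(O)c(O)c(OC)c1 | intermediate
9 | 6-(benzyloxy)-3-(3,4-dihydroxy-5-methoxyphenyl)-7-methoxy-4H-chromen-4-one | COc1cc2occ(-c3cc(O)c(O)c(OC)c3)c(=O)c2cc1OCc1ccccc1 | intermediate
10 | 6-(benzyloxy)-7-methoxy-3-(3,4,5-trimethoxyphenyl)-4H-chromen-4-one | COc1cc2occ(-c3cc(OC)c(OC)c(OC)c3)c(=O)c2cc1OCc1ccccc1 | intermediate
11 | 6-hydroxy-7-methoxy-3-(3,4,5-trimethoxyphenyl)-4H-chromen-4-one | COc1cc2occ(-c3cc(OC)c(OC)c(OC)c3)c(=O)c2cc1O | target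

Total step count: 6.
Longest linear sequence: 6 steps (1 to 11).

**Steps most likely to fail**

**Step 4.**
- Risks:
  - Self-condensation of the o-quinone, or its capture by liberated amine, may outrun C–C bond formation.
  - Regiocontrol in the conjugate addition may erode.
  - Compound 4 may close under acid to the C3-unsubstituted pyranone before it is arylated.
  - The catechol product may be oxidised further at the anode.
- Fallback (known chemistry): it sets out from 4. Iodine in methanol at rt effects α-iodination with ring closure to 6-(benzyloxy)-3-iodo-7-methoxy-4H-chromen-4-one F1. Suzuki–Miyaura coupling of F1 with commercial (3,4,5-trimethoxyphenyl)boronic acid F2 follows (Pd(dppf)Cl2, Na2CO3, dioxane–H2O, 80 °C). The fallback comes back to the route at 10 and bypasses 9 and step 5.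

**Step 1.**
- Risks:
  - O-acylation may compete with C-acylation.
  - The hydroquinone may be oxidised in the hot Lewis acid medium.
  - Acylation may occur at the carbon ortho to the other hydroxyl.
- Fallback: it reverses the logic by buying the aryl ketone and installing the oxygen. It replaces starting material 1 with commercial 1-(2-hydroxy-4-methoxyphenyl)ethan-1-one (paeonol) F3. Elbs persulfate oxidation (K2S2O8, aq NaOH, rt) should place a sulfate para to the phenol, giving potassium 5-acetyl-4-hydroxy-2-methoxyphenyl sulfate F4. Hot aqueous HCl hydrolyses the sulfate, and the fallback comes back to the route at 2.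

**Step 6.**
- Risks:
  - Saturation of the C2=C3 bond may compete with C–O cleavage.
  - Debenzylation may stall on a poorly soluble substrate.
- Fallback: it sets out from 10 and replaces reduction with Lewis acid mediated benzyl transfer. BCl3 with pentamethylbenzene as cation scavenger is used in CH2Cl2 at −78 °C. At that temperature the conditions should spare aryl methyl ethers and cannot touch the enone. The fallback comes back to the route at 11 and makes no new compound (F0).

**Further compounds**
F1 | step 4 | 6-(benzyloxy)-3-iodo-7-methoxy-4H-chromen-4-one | COc1cc2occ(I)c(=O)c2cc1OCc1ccccc1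
F2 | step 4 | (3,4,5-trimethoxyphenyl)boronic acid (commercial) | COc1cc(B(O)O)cc(OC)c1OC
F3 | step 1 | 1-(2-hydroxy-4-methoxyphenyl)ethan-1-one (paeonol, commercial) | CC(=O)c1ccc(OC)cc1O
F4 | step 1 | potassium 5-acetyl-4-hydroxy-2-methoxyphenyl sulfate | CC(=O)c1cc(OS(=O)(=O)[O-])c(OC)cc1O.[K+]
F0 | step 6 | none | none
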